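**Strategy.** The oxolane (O1; C2 bearing guaiacyl ring A; C3 and C4 methyl-bearing; C5 bearing guaiacyl ring B) is closed at O1–C5. The feature exploited is the 4,5-cis relation of ring B to the C4 methyl beside a 2,3-trans, 3,4-trans array: cut at O1–C5 with inversion, the core is an all-(S), syn,anti 1,4-diaryl-2,3-dimethylbutane with a ketone at C2 and a mesylate at C5. In one operation, Felkin-controlled hydride reduction and 5-exo-tet SN2 displacement set C2, invert C5 and close the ring; a tosyloxy group on ring B suppresses ionisation. The precursor comes from an anti-crotylation-derived trans,trans-lactone and an aryllithium; the enantiomeric threo arms are then grown one after the other from lactate derivatives.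

Key step: step 8

Assumption: γ-hydroxy ketone 10 is taken to react in its open-chain form; its cyclic hemiketal tautomer is in equilibrium with it and is drained through the open form on mesylation.

**Step 1**
Reactants: 1 vanillin
Product: 2 4-formyl-2-methoxyphenyl 4-methylbenzenesulfonate
Conditions: TsCl, Et3N, DMAP (cat.), CH2Cl2, 0 °C → rt
Reagents that add atoms: 4-methylbenzenesulfonyl chloride, Cc1ccc(S(=O)(=O)Cl)cc1
Why: O-sulfonylation of the phenol; the tosyloxy group protects ring B and makes it electron-poor for the later SN2 closure.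

**Step 2**
Reactants: 2 4-formyl-2-methoxyphenyl 4-methylbenzenesulfonate; 3 (E)-crotylboronic acid pinacol ester
Product: 4 4-[(1S,2S)-1-hydroxy-2-methylbut-3-en-1-yl]-2-methoxyphenyl 4-methylbenzenesulfonate
Conditions: (S)-TRIP ((S)-3,3'-bis(2,4,6-triisopropylphenyl)-1,1'-binaphthalene-2,2'-diyl hydrogen phosphate, 5 mol%), toluene, −30 °C; aqueous work-up
Reagents that add atoms: none
Why: Chiral phosphoric acid-catalysed crotylboration through a closed chair transition state, in which the (E)-boronate gives the anti relation and the (S)-catalyst, the antipode that directs attack to the Si face of aryl aldehydes, should set (1S,2S).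

**Step 3**
Reactants: 4 the (1S,2S)-homoallylic alcohol
Product: 5 4-[(1S,2S)-1,4-dihydroxy-2-methylbutyl]-2-methoxyphenyl 4-methylbenzenesulfonate
Conditions: 9-BBN, THF, 0 °C → rt; then H2O2, aq. NaOH, 0 °C
Reagents that add atoms: hydrogen peroxide, OO
Why: Hydroboration–oxidation: the hindered borane adds anti-Markovnikov to the terminal alkene and cold alkaline peroxide replaces boron by hydroxyl without touching the two stereocentres or the aryl sulfonate.

**Step 4**
Reactants: 5 the (1S,2S)-1,4-diol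
Product: 6 (4S,5S)-4-methyl-5-[3-methoxy-4-(tosyloxy)phenyl]oxolan-2-one
Conditions: TEMPO (cat.), PhI(OAc)2, CH2Cl2, rt
Reagents that add atoms: none
Why: TEMPO/PhI(OAc)2 oxidative lactonisation: the primary alcohol is oxidised selectively, the hydroxy aldehyde closes to the lactol and this is oxidised on to the γ-lactone, the anti diol giving the 4,5-trans lactone.

**Step 5**
Reactants: 6 the (4S,5S)-lactone
Product: 7 (3S,4S,5S)-3,4-dimethyl-5-[3-methoxy-4-(tosyloxy)phenyl]oxolan-2-one (all-trans)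
Conditions: LiN(SiMe3)2, THF, −78 °C; then MeI
Reagents that add atoms: iodomethane, CI
Why: Lactone enolate alkylation: iodomethane approaches the lithium enolate anti to the adjacent C4 methyl, which should set C3 as (S) and give the all-trans lactone.

**Step 6**
Reactants: 7 the all-trans lactone; 8 1-(benzyloxy)-4-bromo-2-methoxybenzene
Product: 10 (2S,3S,4S)-1-[4-(benzyloxy)-3-methoxyphenyl]-4-hydroxy-4-[3-methoxy-4-(tosyloxy)phenyl]-2,3-dimethylbutan-1-one, via aryllithium 9 (not isolated)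
Conditions: 8, n-BuLi, THF, −78 °C; then 7, −78 °C; H2O quench
Reagents that add atoms: none
Why: Bromine–lithium exchange followed by a single nucleophilic addition to the lactone: the tetrahedral lithium hemiketalate persists at −78 °C, so the γ-hydroxy aryl ketone forms only on quench and no stereocentre is touched.

**Step 7**
Reactants: 10 the γ-hydroxy ketone
Product: 11 (2S,3S,4S)-1-[4-(benzyloxy)-3-methoxyphenyl]-4-(methanesulfonyloxy)-4-[3-methoxy-4-(tosyloxy)phenyl]-2,3-dimethylbutan-1-one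
Conditions: MsCl, Et3N, CH2Cl2, −20 °C; used without storage
Reagents that add atoms: methanesulfonyl chloride, CS(=O)(=O)Cl
Why: Sulfonylation of the secondary benzylic alcohol with retention (O–S bond formation); the electron-poor ring B should keep the benzylic mesylate from ionising.

**Step 8**
Reactants: 11 the γ-mesyloxy ketone
Product: 13 (2S,3S,4S,5R)-2-[4-(benzyloxy)-3-methoxyphenyl]-5-[3-methoxy-4-(tosyloxy)phenyl]-3,4-dimethyloxolane, via lithium alkoxide 12 (not isolated)
Conditions: LiBH(s-Bu)3, THF, −78 °C → rt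
Reagents that add atoms: none
Why: The bulky hydride adds to the aryl ketone in the Felkin–Anh sense (anti to the C3 branch, past hydrogen and not methyl) to give the (S)-configured lithium alkoxide 12, whose oxygen then attacks the benzylic C–OMs carbon from the rear in an intramolecular Williamson etherification. The closest known reaction type is the reductive cyclisation of γ-halo or γ-sulfonyloxy aryl ketones to 2-aryltetrahydrofurans. The oxolane closes in the 5-exo-tet mode by formation of the O1–C5 bond. C2 (new) is set by 1,2-induction from the adjacent methyl-bearing centre, and C5 is set by stereospecific inversion of the crotylation-derived (S)-mesylate to (R), which places ring B cis to the C4 methyl, the relation a cationic closure would not be expected to give. The step needs SN2 over SN1 and hydride attack at the ketone in preference to the sulfonates: the para-tosyloxy group on ring B destabilises the benzylic cation, ring A carries only the nucleophilic oxygen so its electron-rich benzylic position is never activated, and LiBH(s-Bu)3 is too hindered to displace sulfonates at low temperature.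

**Step 9**
Reactants: 13 the oxolane tosylate
Product: 14 4-[(2R,3S,4S,5S)-5-[4-(benzyloxy)-3-methoxyphenyl]-3,4-dimethyloxolan-2-yl]-2-methoxyphenol
Conditions: KOH, MeOH/THF/H2O, 60 °C; then aq. NH4Cl
Reagents that add atoms: none
Why: Hydrolytic cleavage of the aryl sulfonate by attack of hydroxide at sulfur; benzyl ether, oxolane and all stereocentres are inert to base.

**Step 10**
Reactants: 14 the ring B phenol; 15 ethyl (R)-lactate
Product: 16 ethyl (2S)-2-{4-[(2R,3S,4S,5S)-5-[4-(benzyloxy)-3-methoxyphenyl]-3,4-dimethyloxolan-2-yl]-2-methoxyphenoxy}propanoate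
Conditions: PPh3, DIAD, THF, 0 °C → rt
Reagents that add atoms: none
Why: Mitsunobu etherification: the phenoxide displaces the activated lactate hydroxyl by SN2 with inversion, so the (R)-lactate gives the (S)-2-aryloxypropanoate.

**Step 11**
Reactants: 16 the ring B ester; 17 3,4-dimethoxyphenylmagnesium bromide
Product: 19 (2S)-2-{4-[(2R,3S,4S,5S)-5-[4-(benzyloxy)-3-methoxyphenyl]-3,4-dimethyloxolan-2-yl]-2-methoxyphenoxy}-1-(3,4-dimethoxyphenyl)propan-1-one, via Weinreb amide 18 (not isolated)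
Conditions: MeNHOMe·HCl, i-PrMgCl, THF, −20 °C; then 17, −20 → 0 °C; aq. NH4Cl
Reagents that add atoms: none
Why: Weinreb ketone synthesis in one flask: the magnesium amide converts the ester into the N-methoxy-N-methylamide, whose chelated tetrahedral adduct with the aryl Grignard reagent prevents over-addition and keeps the α-stereocentre from enolising until the quench.

**Step 12**
Reactants: 19 the ring B arm ketone
Product: 20 (1S,2S)-2-{4-[(2R,3S,4S,5S)-5-[4-(benzyloxy)-3-methoxyphenyl]-3,4-dimethyloxolan-2-yl]-2-methoxyphenoxy}-1-(3,4-dimethoxyphenyl)propan-1-ol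
Conditions: n-Bu4NBH4, CH2Cl2/MeOH, −40 °C
Reagents that add atoms: none
Why: Felkin–Anh (polar) reduction: with a non-chelating ammonium counter-ion the hydride should attack the ketone anti to the α-aryloxy group and give the threo carbinol, (1S,2S) from the (S)-ether.

**Step 13**
Reactants: 20 the benzyl ether
Product: 21 4-[(2S,3S,4S,5R)-5-{4-[(1S,2S)-1-(3,4-dimethoxyphenyl)-1-hydroxypropan-2-yl]oxy-3-methoxyphenyl}-3,4-dimethyloxolan-2-yl]-2-methoxyphenol
Conditions: H2 (1 atm), Pd/C, EtOAc, rt; stopped when 20 is consumed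
Reagents that add atoms: none
Why: Catalytic hydrogenolysis of the benzyl aryl ether, which should be cleaved faster than the benzylic C–O bonds of the oxolane and of the secondary carbinol under neutral conditions.

**Step 14**
Reactants: 21 the ring A phenol; 22 ethyl (2S)-2-(tosyloxy)propanoate
Product: 23 ethyl (2R)-2-{4-[(2S,3S,4S,5R)-5-{4-[(1S,2S)-1-(3,4-dimethoxyphenyl)-1-hydroxypropan-2-yl]oxy-3-methoxyphenyl}-3,4-dimethyloxolan-2-yl]-2-methoxyphenoxy}propanoate
Conditions: K2CO3, MeCN, 60 °C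
Reagents that add atoms: none
Why: Williamson O-alkylation: carbonate deprotonates only the phenol and leaves the secondary carbinol untouched, and the phenoxide displaces the α-tosyloxy group by SN2 with inversion, so the (S)-sulfonate gives the (R)-2-aryloxypropanoate.

**Step 15**
Reactants: 23 the ring A ester; 17 3,4-dimethoxyphenylmagnesium bromide
Product: 25 (2R)-1-(3,4-dimethoxyphenyl)-2-{4-[(2S,3S,4S,5R)-5-{4-[(1S,2S)-1-(3,4-dimethoxyphenyl)-1-hydroxypropan-2-yl]oxy-3-methoxyphenyl}-3,4-dimethyloxolan-2-yl]-2-methoxyphenoxy}propan-1-one, via Weinreb amide magnesium alkoxide 24 (not isolated)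
Conditions: MeNHOMe·HCl, i-PrMgCl (excess), THF, −20 °C; then 17, −20 → 0 °C; aq. NH4Cl
Reagents that add atoms: none
Why: Weinreb ketone synthesis in one flask: a further equivalent of i-PrMgCl masks the ring B arm carbinol as its magnesium alkoxide, the ester becomes the N-methoxy-N-methylamide, and its chelated adduct with the aryl Grignard reagent stops at the ketone stage without enolisation of the α-stereocentre.

**Step 16**
Reactants: 25 the ring A arm ketone
Product: 26 (1R,2R)-1-(3,4-dimethoxyphenyl)-2-{4-[(2S,3S,4S,5R)-5-{4-[(1S,2S)-1-(3,4-dimethoxyphenyl)-1-hydroxypropan-2-yl]oxy-3-methoxyphenyl}-3,4-dimethyloxolan-2-yl]-2-methoxyphenoxy}propan-1-ol (target)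
Conditions: n-Bu4NBH4, CH2Cl2/MeOH, −40 °C
Reagents that add atoms: none
Why: Felkin–Anh (polar) reduction: the hydride should attack anti to the α-aryloxy group and give the threo carbinol, (1R,2R) from the (R)-ether, while the finished ring B arm is not affected.

**Compound list**
1 | vanillin | COc1cc(C=O)ccc1O | starting material
2 | 4-formyl-2-methoxyphenyl 4-methylbenzenesulfonate | COc1cc(C=O)ccc1OS(=O)(=O)c1ccc(C)cc1 | intermediate
3 | (E)-crotylboronic acid pinacol ester | C/C=C/CB1OC(C)(C)C(C)(C)O1 | starting material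
4 | 4-[(1S,2S)-1-hydroxy-2-methylbut-3-en-1-yl]-2-methoxyphenyl 4-methylbenzenesulfonate | C=C[C@H](C)[C@H](O)c1ccc(OS(=O)(=O)c2ccc(C)cc2)c(OC)c1 | intermediate
5 | 4-[(1S,2S)-1,4-dihydroxy-2-methylbutyl]-2-methoxyphenyl 4-methylbenzenesulfonate | OCC[C@H](C)[C@H](O)c1ccc(OS(=O)(=O)c2ccc(C)cc2)c(OC)c1 | intermediate
6 | (4S,5S)-4-methyl-5-[3-methoxy-4-(tosyloxy)phenyl]oxolan-2-one | O=C1O[C@H](c2ccc(OS(=O)(=O)c3ccc(C)cc3)c(OC)c2)[C@@H](C)C1 | intermediate
7 | (3S,4S,5S)-3,4-dimethyl-5-[3-methoxy-4-(tosyloxy)phenyl]oxolan-2-one | O=C1O[C@H](c2ccc(OS(=O)(=O)c3ccc(C)cc3)c(OC)c2)[C@@H](C)[C@@H]1C | intermediate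
8 | 1-(benzyloxy)-4-bromo-2-methoxybenzene | COc1cc(Br)ccc1OCc1ccccc1 | starting material
9 | [4-(benzyloxy)-3-methoxyphenyl]lithium | COc1cc([Li])ccc1OCc1ccccc1 | intermediate
10 | (2S,3S,4S)-1-[4-(benzyloxy)-3-methoxyphenyl]-4-hydroxy-4-[3-methoxy-4-(tosyloxy)phenyl]-2,3-dimethylbutan-1-one | COc1cc(C(=O)[C@@H](C)[C@H](C)[C@H](O)c2ccc(OS(=O)(=O)c3ccc(C)cc3)c(OC)c2)ccc1OCc1ccccc1 | intermediate
11 | (2S,3S,4S)-1-[4-(benzyloxy)-3-methoxyphenyl]-4-(methanesulfonyloxy)-4-[3-methoxy-4-(tosyloxy)phenyl]-2,3-dimethylbutan-1-one | COc1cc(C(=O)[C@@H](C)[C@H](C)[C@H](OS(C)(=O)=O)c2ccc(OS(=O)(=O)c3ccc(C)cc3)c(OC)c2)ccc1OCc1ccccc1 | intermediate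
12 | lithium (1S,2S,3S,4S)-1-[4-(benzyloxy)-3-methoxyphenyl]-4-(methanesulfonyloxy)-4-[3-methoxy-4-(tosyloxy)phenyl]-2,3-dimethylbutan-1-olate | COc1cc([C@@H]([O-])[C@@H](C)[C@H](C)[C@H](OS(C)(=O)=O)c2ccc(OS(=O)(=O)c3ccc(C)cc3)c(OC)c2)ccc1OCc1ccccc1.[Li+] | intermediate
13 | (2S,3S,4S,5R)-2-[4-(benzyloxy)-3-methoxyphenyl]-5-[3-methoxy-4-(tosyloxy)phenyl]-3,4-dimethyloxolane | COc1cc([C@H]2O[C@@H](c3ccc(OS(=O)(=O)c4ccc(C)cc4)c(OC)c3)[C@@H](C)[C@@H]2C)ccc1OCc1ccccc1 | intermediate
14 | 4-[(2R,3S,4S,5S)-5-[4-(benzyloxy)-3-methoxyphenyl]-3,4-dimethyloxolan-2-yl]-2-methoxyphenol | COc1cc([C@H]2O[C@@H](c3ccc(O)c(OC)c3)[C@@H](C)[C@@H]2C)ccc1OCc1ccccc1 | intermediate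
15 | ethyl (R)-lactate | CCOC(=O)[C@@H](C)O | starting material
16 | ethyl (2S)-2-{4-[(2R,3S,4S,5S)-5-[4-(benzyloxy)-3-methoxyphenyl]-3,4-dimethyloxolan-2-yl]-2-methoxyphenoxy}propanoate | COc1cc([C@H]2O[C@@H](c3ccc(O[C@@H](C)C(=O)OCC)c(OC)c3)[C@@H](C)[C@@H]2C)ccc1OCc1ccccc1 | intermediate
17 | 3,4-dimethoxyphenylmagnesium bromide | COc1ccc([Mg]Br)cc1OC | starting material
18 | (2S)-2-{4-[(2R,3S,4S,5S)-5-[4-(benzyloxy)-3-methoxyphenyl]-3,4-dimethyloxolan-2-yl]-2-methoxyphenoxy}-N-methoxy-N-methylpropanamide | COc1cc([C@H]2O[C@@H](c3ccc(O[C@@H](C)C(=O)N(C)OC)c(OC)c3)[C@@H](C)[C@@H]2C)ccc1OCc1ccccc1 | intermediate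
19 | (2S)-2-{4-[(2R,3S,4S,5S)-5-[4-(benzyloxy)-3-methoxyphenyl]-3,4-dimethyloxolan-2-yl]-2-methoxyphenoxy}-1-(3,4-dimethoxyphenyl)propan-1-one | COc1cc([C@H]2O[C@@H](c3ccc(O[C@@H](C)C(=O)c4ccc(OC)c(OC)c4)c(OC)c3)[C@@H](C)[C@@H]2C)ccc1OCc1ccccc1 | intermediate
20 | (1S,2S)-2-{4-[(2R,3S,4S,5S)-5-[4-(benzyloxy)-3-methoxyphenyl]-3,4-dimethyloxolan-2-yl]-2-methoxyphenoxy}-1-(3,4-dimethoxyphenyl)propan-1-ol | COc1cc([C@H]2O[C@@H](c3ccc(O[C@@H](C)[C@@H](O)c4ccc(OC)c(OC)c4)c(OC)c3)[C@@H](C)[C@@H]2C)ccc1OCc1ccccc1 | intermediate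
21 | 4-[(2S,3S,4S,5R)-5-{4-[(1S,2S)-1-(3,4-dimethoxyphenyl)-1-hydroxypropan-2-yl]oxy-3-methoxyphenyl}-3,4-dimethyloxolan-2-yl]-2-methoxyphenol | COc1cc([C@H]2O[C@@H](c3ccc(O[C@@H](C)[C@@H](O)c4ccc(OC)c(OC)c4)c(OC)c3)[C@@H](C)[C@@H]2C)ccc1O | intermediate
22 | ethyl (2S)-2-(tosyloxy)propanoate | CCOC(=O)[C@H](C)OS(=O)(=O)c1ccc(C)cc1 | starting material
23 | ethyl (2R)-2-{4-[(2S,3S,4S,5R)-5-{4-[(1S,2S)-1-(3,4-dimethoxyphenyl)-1-hydroxypropan-2-yl]oxy-3-methoxyphenyl}-3,4-dimethyloxolan-2-yl]-2-methoxyphenoxy}propanoate | CCOC(=O)[C@@H](C)Oc1ccc([C@H]2O[C@@H](c3ccc(O[C@@H](C)[C@@H](O)c4ccc(OC)c(OC)c4)c(OC)c3)[C@@H](C)[C@@H]2C)cc1OC | intermediate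
24 | chloromagnesium alkoxide of (2R)-2-{4-[(2S,3S,4S,5R)-5-{4-[(1S,2S)-1-(3,4-dimethoxyphenyl)-1-hydroxypropan-2-yl]oxy-3-methoxyphenyl}-3,4-dimethyloxolan-2-yl]-2-methoxyphenoxy}-N-methoxy-N-methylpropanamide | CON(C)C(=O)[C@@H](C)Oc1ccc([C@H]2O[C@@H](c3ccc(O[C@@H](C)[C@@H](O[Mg]Cl)c4ccc(OC)c(OC)c4)c(OC)c3)[C@@H](C)[C@@H]2C)cc1OC | intermediate
25 | (2R)-1-(3,4-dimethoxyphenyl)-2-{4-[(2S,3S,4S,5R)-5-{4-[(1S,2S)-1-(3,4-dimethoxyphenyl)-1-hydroxypropan-2-yl]oxy-3-methoxyphenyl}-3,4-dimethyloxolan-2-yl]-2-methoxyphenoxy}propan-1-one | COc1ccc(C(=O)[C@@H](C)Oc2ccc([C@H]3O[C@@H](c4ccc(O[C@@H](C)[C@@H](O)c5ccc(OC)c(OC)c5)c(OC)c4)[C@@H](C)[C@@H]3C)cc2OC)cc1OC | intermediate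
26 | (1R,2R)-1-(3,4-dimethoxyphenyl)-2-{4-[(2S,3S,4S,5R)-5-{4-[(1S,2S)-1-(3,4-dimethoxyphenyl)-1-hydroxypropan-2-yl]oxy-3-methoxyphenyl}-3,4-dimethyloxolan-2-yl]-2-methoxyphenoxy}propan-1-ol | COc1ccc([C@@H](O)[C@@H](C)Oc2ccc([C@H]3O[C@@H](c4ccc(O[C@@H](C)[C@@H](O)c5ccc(OC)c(OC)c5)c(OC)c4)[C@@H](C)[C@@H]3C)cc2OC)cc1OC | target

**Total step count:** 16. **Longest linear sequence:** 16 steps (1 → 26).

**Steps most likely to fail**

Step 8. Hydride delivery may show incomplete Felkin facial control, and rear-side displacement may be eroded if the alkoxide forms while the benzylic sulfonate is warming. The fallback sets out from keto mesylate 11 and separates the two events, putting the new stereocentre under catalyst control. Corey–Bakshi–Shibata reduction ((R)-2-methyl-CBS-oxazaborolidine, catecholborane, toluene, −78 °C) should give the (1S)-configured hydroxy mesylate F1 with the aryl group as the large substituent. Cold deprotonation with KN(SiMe3)2 (THF, −78 → 0 °C) then closes the ring by SN2 with inversion, and the sequence returns to the route at oxolane 13.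

Step 12. Facial selectivity in the substrate-controlled reduction may be insufficient, with partial chelation control leaking to the erythro carbinol; the same question recurs in step 16. The fallback sets out from ester 16. i-Bu2AlH (CH2Cl2, −78 °C) would give the aldehyde F2. Chelation-controlled addition of Grignard reagent 17 (MgBr2·OEt2, CH2Cl2, −78 °C) should deliver the aryl group anti to the methyl on the five-membered magnesium chelate and so give the threo carbinol, returning at alcohol 20.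

Step 6. A second addition of the aryllithium after premature collapse of the hemiketalate, or attack at the sulfonyl sulfur of the tosylate, may compete. The fallback sets out from lactone 7. Aminolysis with MeNHOMe·HCl/AlMe3 (CH2Cl2, 0 °C) would open it to the hydroxy Weinreb amide F3, which is silylated at once (Et3SiCl, imidazole) to the silyl ether F4. Aryllithium 9 should then stop at the silyloxy ketone F5, and HF·pyridine (THF, 0 °C) removes the silyl group to return at hydroxy ketone 10.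

**Further compounds**
F1 | step 8 | (1S,2S,3S,4S)-4-[4-(benzyloxy)-3-methoxyphenyl]-4-hydroxy-1-[3-methoxy-4-(tosyloxy)phenyl]-2,3-dimethylbutyl methanesulfonate | COc1cc([C@@H](O)[C@@H](C)[C@H](C)[C@H](OS(C)(=O)=O)c2ccc(OS(=O)(=O)c3ccc(C)cc3)c(OC)c2)ccc1OCc1ccccc1
F2 | step 12 | (2S)-2-{4-[(2R,3S,4S,5S)-5-[4-(benzyloxy)-3-methoxyphenyl]-3,4-dimethyloxolan-2-yl]-2-methoxyphenoxy}propanal | COc1cc([C@H]2O[C@@H](c3ccc(O[C@@H](C)C=O)c(OC)c3)[C@@H](C)[C@@H]2C)ccc1OCc1ccccc1
F3 | step 6 | (2S,3S,4S)-4-hydroxy-N-methoxy-4-[3-methoxy-4-(tosyloxy)phenyl]-N,2,3-trimethylbutanamide | CON(C)C(=O)[C@@H](C)[C@H](C)[C@H](O)c1ccc(OS(=O)(=O)c2ccc(C)cc2)c(OC)c1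
F4 | step 6 | (2S,3S,4S)-N-methoxy-4-[3-methoxy-4-(tosyloxy)phenyl]-N,2,3-trimethyl-4-(triethylsilyloxy)butanamide | CON(C)C(=O)[C@@H](C)[C@H](C)[C@H](O[Si](CC)(CC)CC)c1ccc(OS(=O)(=O)c2ccc(C)cc2)c(OC)c1
F5 | step 6 | (2S,3S,4S)-1-[4-(benzyloxy)-3-methoxyphenyl]-4-[3-methoxy-4-(tosyloxy)phenyl]-2,3-dimethyl-4-(triethylsilyloxy)butan-1-one | COc1cc(C(=O)[C@@H](C)[C@H](C)[C@H](O[Si](CC)(CC)CC)c2ccc(OS(=O)(=O)c3ccc(C)cc3)c(OC)c2)ccc1OCc1ccccc1
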